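Target cannot reach the whole charge of starting material: 0.0200 M of protic impurity takes its share, leaving room for 80.0% of the charge.

    reagent + free catalyst → catalyst intermediate A (k1 = 6.5 M⁻¹ h⁻¹, Ea1 = 58.0 kJ mol⁻¹)
    catalyst intermediate A → catalyst intermediate B (k2 = 6.4 h⁻¹, Ea2 = 75.0 kJ mol⁻¹)
    starting material + catalyst intermediate B ⇌ catalyst intermediate C (K3 = 23 M⁻¹, k3 = 2.5 M⁻¹ h⁻¹, Ea3 = 63.0 kJ mol⁻¹, ΔH3 = −25.0 kJ mol⁻¹)
    catalyst intermediate C → free catalyst + target (k4 = 11 h⁻¹, Ea4 = 75.0 kJ mol⁻¹)
    starting material + protic impurity → quenched substrate (k5 = 2.8 M⁻¹ h⁻¹, Ea5 = 53.0 kJ mol⁻¹)
    (constants at −20 °C)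

| flask | starting material | reagent | protic impurity | free catalyst | time | remark | temperature |
|---|---|---|---|---|---|---|---|
| Tuesday's | 0.10 M | 0.0900 M | 0.0200 M | 15 mM | 4.0 d | everything together at the start at −40 °C, warmed to −20 °C at 3.0 d |  |
| Saturday's | 0.10 M | 0.0900 M (fed, over 3.0 d) | 0.0200 M | 15 mM | 4.0 d | all else is in the flask from the start; the feed brings no volume worth counting | −20 °C |
| Monday's | 0.10 M (fed, over 3.0 d) | 0.0900 M | 0.0200 M | 15 mM | 4.0 d | the addition at −40 °C, then warmed to −20 °C; the feed brings no volume worth counting |  |
| Thursday's | 0.10 M (fed, over 3.0 d) | 0.0900 M | 0.0200 M | 15 mM | 4.0 d | all else is in the flask from the start; the feed brings no volume worth counting | −20 °C |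

- the list of constants is for −20 °C, to be carried to other temperatures by the activation energies and enthalpies

- which flask leads in amount of target, in percent of the starting material charged ("all alike" within 1.5 percentage points) (Tuesday's / Saturday's / Monday's / Thursday's / all alike)
- how much target is there at the end, in percent of the starting material charged: Tuesday's
- how much target is there at the end, in percent of the starting material charged: Saturday's
- how much target is there at the end, in percent of the starting material charged: Monday's
- how much target is there at the end, in percent of the starting material charged: Thursday's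

This is my note for whoever takes over the bench. The reckoning is mine.

1. I count two meetings in the cycle: free catalyst with reagent, and catalyst intermediate B with starting material. At −20 °C, catalyst intermediate A moves on at 6.4 h⁻¹, faster than free catalyst takes up the full reagent charge at 0.585 h⁻¹. Catalyst intermediate C gives target at 11 h⁻¹, faster than catalyst intermediate B takes up the full starting material charge at 0.250 h⁻¹.

2. Loading the catalyst costs 10.8 mM of reagent. That leaves 79.2 mM, close to the 80.0 mM of starting material with room. So I let the two fall together. I expect catalyst intermediate B to be the main resting state, holding 72.2% of the catalyst, with free catalyst beside it.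

3. In this reckoning, the starting material with room then decays pseudo-first-order. I call its rate the clock: the catalyst charge times the product of the two constants over their sum 0.0271 h⁻¹.

4. At −40 °C the clock reads 0.00219 h⁻¹, slower than the warm clock by a factor of 12.4.

5. The logarithm of that amount falls by clock times time, and stages add. I treat a feed as a batch arriving halfway through it.

6. So I expect Tuesday's at 0.808 lifetimes to give 44.3%. Monday's at 0.729 should give 41.4%. Saturday's at 1.62 should give 64.2%, and Thursday's, with the same count, 64.2%. I cannot part those two.

7. Do not cool a warm flask: a cold hour counts for far less.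

The forecast parts them: Saturday's leads, with 43% for Tuesday's, 67% for Saturday's, 41% for Monday's and 60% for Thursday's. In the cold, it says, “the cycle barely turns over”.

The flasks give 42.3% for Tuesday's, 64.7% for Saturday's, 41.1% for Monday's and 61.6% for Thursday's, so Saturday's leads and the forecast holds. At the end, Saturday's keeps 15% of its starting material unbound, and my count for Saturday's left 15.8% of the charge. A flask like Saturday's kept at −35 °C has 0.257 lifetimes, which reckons to 18.1% target. It gives 17.0%, with starting material still at 63.0%.

The rate constants were set for the occasion; the result is computed.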